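A direct plan would build the arene first: benzaldehyde A1 (2,3,5-trimethoxy-4-methylbenzaldehyde) would be joined to carbamate A2 (4-methylpent-3-en-1-yl N,N-diisopropylcarbamate) after its sparteine-mediated lithiation. The carbinol would be oxidised to aryl ketone A3 and methylenated, the carbamate would be exchanged for the angelate to give the trimethoxyarene ester A4, and the hydroquinone would be unmasked last through quinone A5 with (NH4)2Ce(NO3)6 and dithionite.
Its weakest steps would be:
- The carbamate lithiation, aldehyde addition, oxidation and methylenation: the only stereocentre would depend on a stoichiometric, scarce chiral diamine, a carbinol centre would be made and then destroyed, and the stereocentre would sit alpha to an aryl ketone during a Lewis-acidic titanium/zinc methylenation, where it can epimerise.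
- The reductive removal of the carbamate with LiAlH4 at reflux followed by re-acylation: two steps that build nothing, ending in a forced angeloylation of a hindered alcohol with risk of Z-to-E drift to the tiglate.
- The final oxidative demethylation: a strong one-electron oxidant would meet an electron-rich styrene, a trisubstituted alkene and the angelate, para- versus ortho-quinone selectivity would be open, and the vinylquinone can dimerise.

**Retrosynthetic overview**
The hydroquinone ring is made last instead of being carried through. C2(OH), C3(OMe), C4(Me) and C5(OH) come from 3-methoxy-4-methylcyclobutenedione 3, and C1 and C6-H from one vinyl unit of a diene. Thermal ring expansion of 4-hydroxycyclobutenone 14 forms the C5–C6 bond and gives the free hydroquinone at the correct oxidation level, so no oxidative demethylation is needed.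
That vinyl unit and the exocyclic C=CH2 of the side chain are the two halves of a butadiene-2,3-diyl linchpin (bis-stannane 5). One tin–lithium exchange joins it to Weinreb amide 7, the second to dione 3, so no methylenation next to the stereocentre is needed.
The single stereocentre is set once by catalytic CBS reduction of dienone 9 and acylated as its lithium alkoxide in the coupling flask, so no carbamate and no hydride cleavage are needed. Both epimers of 14 at the ring carbinol converge because that carbon becomes aromatic C2.

Key step: step 7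

Remark: compounds 1, 4, 6 and 11 are taken as purchasable. Compound 14 is carried as both epimers at the cyclobutenone carbinol carbon. Trimethyltin compounds are toxic and volatile and need closed handling.

**Step 1**
Reactants: 1 dimethyl squarate (3,4-dimethoxycyclobut-3-ene-1,2-dione)
Product: 3 3-methoxy-4-methylcyclobut-3-ene-1,2-dione, via lithium alkoxide adduct 2 (not isolated)
Conditions: MeLi (1.05 equiv), THF, −78 °C; then (CF3CO)2O (1.2 equiv), −78 to 0 °C; aq NaHCO3
Reagents that add atoms: methyllithium, [Li]C; water, O
Why: 1,2-addition of MeLi to one squarate carbonyl, then trifluoroacetylation, ionisation and hydration of the adduct with loss of methanol (the standard squarate to 3-alkoxy-4-alkylcyclobutenedione sequence) transposes the carbonyl and places the methyl group next to the remaining methoxy group.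

**Step 2**
Reactants: 4 1,4-dichlorobut-2-yne
Product: 5 2,3-bis(trimethylstannyl)buta-1,3-diene
Conditions: Me3SnLi (2.2 equiv, from Me3SnCl and Li, THF, 0 °C), THF, −78 °C to rt
Reagents that add atoms: trimethylstannyllithium, [Li][Sn](C)(C)C
Why: two successive SN2' displacements of chloride by the stannyl anion (alkyne to chloromethylallene to 1,3-diene) should give the known bis-stannyl diene, a butadiene-2,3-diyl dianion equivalent.

**Step 3**
Reactants: 6 4-methylpent-3-enoic acid
Product: 7 N-methoxy-N,4-dimethylpent-3-enamide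
Conditions: 1,1'-carbonyldiimidazole (1.1 equiv), CH2Cl2, rt; then MeNH(OMe)·HCl (1.2 equiv), rt
Reagents that add atoms: N,O-dimethylhydroxylamine hydrochloride, CNOC.Cl
Why: Weinreb amide formation through the acyl imidazole is mild enough that the beta,gamma-alkene should not move into conjugation.

**Step 4**
Reactants: 5 2,3-bis(trimethylstannyl)buta-1,3-diene, 7 N-methoxy-N,4-dimethylpent-3-enamide
Product: 9 7-methyl-3-methylidene-2-(trimethylstannyl)octa-1,6-dien-4-one, via stannyl dienyllithium 8 (not isolated)
Conditions: 5 (1.2 equiv), MeLi (1.15 equiv), THF, −78 °C, 30 min; then 7 (1.0 equiv), −78 °C, 1 h; sat. aq NH4Cl at −78 °C; crude 9 kept cold and dilute and used at once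
Reagents that add atoms: none
Why: selective mono tin–lithium exchange gives vinyllithium 8, whose addition to the Weinreb amide stops at the chelated tetrahedral intermediate, so the cross-conjugated dienone is released only on cold quench.

**Step 5**
Reactants: 9 7-methyl-3-methylidene-2-(trimethylstannyl)octa-1,6-dien-4-one
Product: 10 (4S)-7-methyl-3-methylidene-2-(trimethylstannyl)octa-1,6-dien-4-ol
Conditions: (R)-Me-CBS oxazaborolidine (20 mol %), catecholborane (1.8 equiv), toluene, −78 °C; MeOH quench, aq NaOH wash
Reagents that add atoms: none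
Why: Corey–Bakshi–Shibata reduction in which the branched stannyl-dienyl group takes the large-group position and the CH2CH=CMe2 chain the small one, so the (R)-catalyst should give the (S)-carbinol (mirror image of the (S)-catalyst/aryl methyl ketone to (R)-alcohol outcome), while 1,2-reduction at −78 °C leaves the vinylstannane and the alkenes untouched.

**Step 6**
Reactants: 10 (4S)-7-methyl-3-methylidene-2-(trimethylstannyl)octa-1,6-dien-4-ol, 3 3-methoxy-4-methylcyclobut-3-ene-1,2-dione, 11 angelic anhydride ((2Z)-2-methylbut-2-enoic anhydride)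
Product: 14 (4S)-2-(1-hydroxy-2-methoxy-3-methyl-4-oxocyclobut-2-en-1-yl)-7-methyl-3-methylideneocta-1,6-dien-4-yl (2Z)-2-methylbut-2-enoate, via alkoxide vinyllithium 12 (not isolated), via dilithium dialkoxide 13 (not isolated)
Conditions: 10 (1.0 equiv), MeLi (2.0 equiv), THF, −78 to −40 °C, 45 min; then 3 (1.05 equiv), −78 °C, 30 min; then 11 (1.05 equiv), −78 to −40 °C; sat. aq NH4Cl
Reagents that add atoms: none
Why: deprotonation and then tin–lithium exchange give alkoxide vinyllithium 12, which adds 1,2 to the more electrophilic carbonyl of 3 (the one flanked by the methoxy-bearing carbon, not the vinylogous ester carbonyl); of the two lithium alkoxides in 13 the unhindered secondary one should be acylated by the anhydride under base-only, catalyst-free conditions that conserve the Z geometry of angelates, the hindered tertiary cyclobutenyl alkoxide is protonated on quench, and the ring carbinol centre, formed without control, is erased in step 7.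

**Step 7**
Reactants: 14 (4S)-2-(1-hydroxy-2-methoxy-3-methyl-4-oxocyclobut-2-en-1-yl)-7-methyl-3-methylideneocta-1,6-dien-4-yl (2Z)-2-methylbut-2-enoate
Product: 17 (3S)-2-(2,5-dihydroxy-3-methoxy-4-methylphenyl)-6-methylhepta-1,5-dien-3-yl (2Z)-2-methylbut-2-enoate, via dienylketene 15 (not isolated), via cyclohexadienone 16 (not isolated)
Conditions: degassed toluene (0.01 M), 110 °C, 1–2 h, Ar, dark; concentration and chromatography under Ar
Reagents that add atoms: none
Why: Heating opens the cyclobutenone by conrotatory 4π-electrocyclic cleavage of the bond between the carbonyl carbon and the carbinol carbon, the donor hydroxyl rotating outward so that the dienyl group turns inward, cis to the ketene in 15. A 6π-electrocyclisation of this dienylketene then joins the ketene carbon to the terminal CH2 of the vinyl unit on the former carbinol carbon (the C5–C6 bond of the arene) to give cyclohexa-2,4-dienone 16, and enolisation to the aromatic ring delivers the free hydroquinone. The closest known reaction type is the Moore rearrangement of 4-alkenyl-4-hydroxycyclobutenones to hydroquinones. The six-membered ring closes by thermal 6π-electrocyclisation across the ketene C=C and the two alkene units of 15, and its substitution pattern (OH, OMe, Me, OH, H, side chain) is fixed by the connectivity of 14. No stereocentre is formed: both ring-carbinol epimers of 14 converge because that carbon becomes aromatic C2, and the (S)-carbinol centre with its angelate lies outside the reacting array. The step needs outward rotation of the hydroxyl (inward rotation would lead to a furanone), secured by the donor character of OH, and it needs only the methylene on the carbon bound to the ring carbinol to reach the ketene, secured because the second methylene is cross-conjugated; high dilution and exclusion of air should suppress Diels–Alder dimerisation of the diene and oxidation of the product.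

## Compound list

1 | dimethyl squarate (3,4-dimethoxycyclobut-3-ene-1,2-dione) | COC1=C(OC)C(=O)C1=O | starting material
2 | lithium 2,3-dimethoxy-1-methyl-4-oxocyclobut-2-en-1-olate | COC1=C(OC)C(C)(O[Li])C1=O | intermediate
3 | 3-methoxy-4-methylcyclobut-3-ene-1,2-dione | COC1=C(C)C(=O)C1=O | intermediate
4 | 1,4-dichlorobut-2-yne | ClCC#CCCl | starting material
5 | 2,3-bis(trimethylstannyl)buta-1,3-diene | C=C([Sn](C)(C)C)C(=C)[Sn](C)(C)C | intermediate
6 | 4-methylpent-3-enoic acid | CC(C)=CCC(=O)O | starting material
7 | N-methoxy-N,4-dimethylpent-3-enamide | CON(C)C(=O)CC=C(C)C | intermediate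
8 | [3-(trimethylstannyl)buta-1,3-dien-2-yl]lithium | [Li]C(=C)C(=C)[Sn](C)(C)C | intermediate
9 | 7-methyl-3-methylidene-2-(trimethylstannyl)octa-1,6-dien-4-one | C=C([Sn](C)(C)C)C(=C)C(=O)CC=C(C)C | intermediate
10 | (4S)-7-methyl-3-methylidene-2-(trimethylstannyl)octa-1,6-dien-4-ol | C=C([Sn](C)(C)C)C(=C)[C@H](CC=C(C)C)O | intermediate
11 | angelic anhydride, (2Z)-2-methylbut-2-enoic anhydride | C/C=C(/C)C(=O)OC(=O)/C(C)=C\C | starting material
12 | lithium (4S)-2-lithio-7-methyl-3-methylideneocta-1,6-dien-4-olate | [Li]C(=C)C(=C)[C@H](CC=C(C)C)O[Li] | intermediate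
13 | dilithium dialkoxide of (4S)-2-(1-hydroxy-2-methoxy-3-methyl-4-oxocyclobut-2-en-1-yl)-7-methyl-3-methylideneocta-1,6-dien-4-ol (both ring-carbinol epimers) | COC1=C(C)C(=O)C1(O[Li])C(=C)C(=C)[C@H](CC=C(C)C)O[Li] | intermediate
14 | (4S)-2-(1-hydroxy-2-methoxy-3-methyl-4-oxocyclobut-2-en-1-yl)-7-methyl-3-methylideneocta-1,6-dien-4-yl (2Z)-2-methylbut-2-enoate (both ring-carbinol epimers) | COC1=C(C)C(=O)C1(O)C(=C)C(=C)[C@H](CC=C(C)C)OC(=O)/C(C)=C\C | intermediate
15 | (4S)-2-[(1Z)-1-hydroxy-2-methoxy-3-methyl-4-oxobuta-1,3-dien-1-yl]-7-methyl-3-methylideneocta-1,6-dien-4-yl (2Z)-2-methylbut-2-enoate | O=C=C(C)/C(OC)=C(/O)C(=C)C(=C)[C@H](CC=C(C)C)OC(=O)/C(C)=C\C | intermediate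
16 | 4-hydroxy-3-methoxy-2-methyl-5-{(3S)-6-methyl-3-[(2Z)-2-methylbut-2-enoyloxy]hepta-1,5-dien-2-yl}cyclohexa-2,4-dien-1-one | O=C1CC(C(=C)[C@H](CC=C(C)C)OC(=O)/C(C)=C\C)=C(O)C(OC)=C1C | intermediate
17 | (3S)-2-(2,5-dihydroxy-3-methoxy-4-methylphenyl)-6-methylhepta-1,5-dien-3-yl (2Z)-2-methylbut-2-enoate | C=C(c1cc(O)c(C)c(OC)c1O)[C@H](CC=C(C)C)OC(=O)/C(C)=C\C | target

Total step count: 7. Longest linear sequence: 5 steps (steps 2, 4, 5, 6, 7; equally steps 3, 4, 5, 6, 7).

## Steps most likely to fail

**Step 6.** The anhydride may also acylate the tertiary cyclobutenyl alkoxide, or the acyl group may move between the two oxygens before the quench, so that site selectivity is lost. The fallback sets out from 10 and comes back at 14, telling the two oxygens apart by protecting groups instead of by rate. Dialkoxide 13 would be made from 10 and 3 as in step 6 but protonated at −78 °C (sat. aq NH4Cl) to give the diol (4S)-2-(1-hydroxy-2-methoxy-3-methyl-4-oxocyclobut-2-en-1-yl)-7-methyl-3-methylideneocta-1,6-dien-4-ol F1. Et3SiOTf (2.5 equiv) and 2,6-lutidine in CH2Cl2 at −78 to 0 °C should silylate both hydroxyls to give the bis-silyl ether (4S)-2-[2-methoxy-3-methyl-4-oxo-1-(triethylsilyloxy)cyclobut-2-en-1-yl]-7-methyl-3-methylidene-4-(triethylsilyloxy)octa-1,6-diene F2. Pyridinium p-toluenesulfonate (10 mol %) in MeOH/CH2Cl2 at 0 °C (methanol exchange at the vinylogous ester is degenerate) should cleave the secondary silyl ether well before the hindered tertiary one to give the secondary alcohol (4S)-2-[2-methoxy-3-methyl-4-oxo-1-(triethylsilyloxy)cyclobut-2-en-1-yl]-7-methyl-3-methylideneocta-1,6-dien-4-ol F3. LiN(SiMe3)2 and 11 in THF at −78 °C would then acylate the only free hydroxyl to give (4S)-2-[2-methoxy-3-methyl-4-oxo-1-(triethylsilyloxy)cyclobut-2-en-1-yl]-7-methyl-3-methylideneocta-1,6-dien-4-yl (2Z)-2-methylbut-2-enoate F4, and pyridine-buffered HF·pyridine in THF at 0 °C would free the tertiary hydroxyl to give 14. No silyl ether is present while the vinyllithium exists, so silyl migration from oxygen to carbon cannot interfere.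

**Step 7.** Part of the material may open with inward rotation of the free hydroxyl, which then captures the ketene as a furanone, or the free hydroquinone may be oxidised or oligomerise while hot. The fallback sets out from 14 and comes back at 17, running the ring expansion on a capped carbinol so that the arene emerges as a masked hydroquinone. Compound 14 would be silylated (Me3SiCl, Et3N, CH2Cl2, 0 °C) to (4S)-2-[2-methoxy-3-methyl-4-oxo-1-(trimethylsilyloxy)cyclobut-2-en-1-yl]-7-methyl-3-methylideneocta-1,6-dien-4-yl (2Z)-2-methylbut-2-enoate F5. Its thermolysis (toluene, 110 °C) cannot lactonise and should give the mono-silylated hydroquinone (3S)-2-[5-hydroxy-3-methoxy-4-methyl-2-(trimethylsilyloxy)phenyl]-6-methylhepta-1,5-dien-3-yl (2Z)-2-methylbut-2-enoate F6. Citric acid in MeOH at 0 °C under argon would remove the aryl silyl ether to give 17.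

**Step 4.** Vinyllithium 8 may deprotonate the alpha-CH2 of amide 7 instead of adding, or the cross-conjugated dienone 9 may dimerise by Diels–Alder reaction before it can be reduced. The fallback sets out from 5 and comes back at 10, replacing the ketone and its asymmetric reduction by aldehyde addition and kinetic resolution. 4-Methylpent-3-en-1-ol F7 would be oxidised with Dess–Martin periodinane (CH2Cl2, 0 °C) to 4-methylpent-3-enal F8. Its addition at −78 °C to 8 (from 5 and MeLi) should give the stable racemic alcohol 7-methyl-3-methylidene-2-(trimethylstannyl)octa-1,6-dien-4-ol F9. Sharpless kinetic resolution (Ti(OiPr)4, D-(−)-diisopropyl tartrate, t-BuOOH (0.6 equiv), 4 Å molecular sieves, CH2Cl2, −20 °C) should consume the (R)-enantiomer as the erythro epoxy alcohol (1R)-4-methyl-1-{(2S)-2-[1-(trimethylstannyl)ethenyl]oxiran-2-yl}pent-3-en-1-ol F10 and leave the (S)-alcohol 10.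

## Further compounds

F1 | step 6 | (4S)-2-(1-hydroxy-2-methoxy-3-methyl-4-oxocyclobut-2-en-1-yl)-7-methyl-3-methylideneocta-1,6-dien-4-ol | COC1=C(C)C(=O)C1(O)C(=C)C(=C)[C@H](CC=C(C)C)O
F2 | step 6 | (4S)-2-[2-methoxy-3-methyl-4-oxo-1-(triethylsilyloxy)cyclobut-2-en-1-yl]-7-methyl-3-methylidene-4-(triethylsilyloxy)octa-1,6-diene | COC1=C(C)C(=O)C1(O[Si](CC)(CC)CC)C(=C)C(=C)[C@H](CC=C(C)C)O[Si](CC)(CC)CC
F3 | step 6 | (4S)-2-[2-methoxy-3-methyl-4-oxo-1-(triethylsilyloxy)cyclobut-2-en-1-yl]-7-methyl-3-methylideneocta-1,6-dien-4-ol | COC1=C(C)C(=O)C1(O[Si](CC)(CC)CC)C(=C)C(=C)[C@H](CC=C(C)C)O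
F4 | step 6 | (4S)-2-[2-methoxy-3-methyl-4-oxo-1-(triethylsilyloxy)cyclobut-2-en-1-yl]-7-methyl-3-methylideneocta-1,6-dien-4-yl (2Z)-2-methylbut-2-enoate | COC1=C(C)C(=O)C1(O[Si](CC)(CC)CC)C(=C)C(=C)[C@H](CC=C(C)C)OC(=O)/C(C)=C\C
F5 | step 7 | (4S)-2-[2-methoxy-3-methyl-4-oxo-1-(trimethylsilyloxy)cyclobut-2-en-1-yl]-7-methyl-3-methylideneocta-1,6-dien-4-yl (2Z)-2-methylbut-2-enoate | COC1=C(C)C(=O)C1(O[Si](C)(C)C)C(=C)C(=C)[C@H](CC=C(C)C)OC(=O)/C(C)=C\C
F6 | step 7 | (3S)-2-[5-hydroxy-3-methoxy-4-methyl-2-(trimethylsilyloxy)phenyl]-6-methylhepta-1,5-dien-3-yl (2Z)-2-methylbut-2-enoate | C=C(c1cc(O)c(C)c(OC)c1O[Si](C)(C)C)[C@H](CC=C(C)C)OC(=O)/C(C)=C\C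
F7 | step 4 | 4-methylpent-3-en-1-ol | CC(C)=CCCO
F8 | step 4 | 4-methylpent-3-enal | CC(C)=CCC=O
F9 | step 4 | racemic 7-methyl-3-methylidene-2-(trimethylstannyl)octa-1,6-dien-4-ol | C=C([Sn](C)(C)C)C(=C)C(CC=C(C)C)O
F10 | step 4 | (1R)-4-methyl-1-{(2S)-2-[1-(trimethylstannyl)ethenyl]oxiran-2-yl}pent-3-en-1-ol | C=C([Sn](C)(C)C)[C@]1(CO1)[C@@H](CC=C(C)C)O
A1 | direct plan | 2,3,5-trimethoxy-4-methylbenzaldehyde | O=Cc1cc(OC)c(C)c(OC)c1OC
A2 | direct plan | 4-methylpent-3-en-1-yl N,N-diisopropylcarbamate | CC(C)=CCCOC(=O)N(C(C)C)C(C)C
A3 | direct plan | (2S)-5-methyl-1-oxo-1-(2,3,5-trimethoxy-4-methylphenyl)hex-4-en-2-yl N,N-diisopropylcarbamate | O=C(c1cc(OC)c(C)c(OC)c1OC)[C@H](CC=C(C)C)OC(=O)N(C(C)C)C(C)C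
A4 | direct plan | (3S)-6-methyl-2-(2,3,5-trimethoxy-4-methylphenyl)hepta-1,5-dien-3-yl (2Z)-2-methylbut-2-enoate | C=C(c1cc(OC)c(C)c(OC)c1OC)[C@H](CC=C(C)C)OC(=O)/C(C)=C\C
A5 | direct plan | (3S)-2-(5-methoxy-4-methyl-3,6-dioxocyclohexa-1,4-dien-1-yl)-6-methylhepta-1,5-dien-3-yl (2Z)-2-methylbut-2-enoate | C=C(C1=CC(=O)C(C)=C(OC)C1=O)[C@H](CC=C(C)C)OC(=O)/C(C)=C\C
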